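**Plan**

- Retrosynthetic cuts: the benzyl and silyl ethers; in the side chain C7–C8 (aldol) and the ring B O–CH2 ether bond to C8 (phenoxide alkylation); at C4 the hydroxyl and the CH2–ring A bond (lactone enolate chemistry); O1–C2 of the oxolane, which leads back to a cyclopropane whose C2–C4 bond is temporary; the cyclopropane to an enal and bromomalonate.
- Enabling feature: in the oxolane (O1, C2, C3, C4, C5) C2 is benzylic and para to the ether oxygen of ring B, and C4 bears C5, which can stand at the carboxyl level. C2–C3–C4 is therefore a cyclopropane with ring B as donor on C2 and two ester acceptors on C4.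
- Forward order: ring B enal → cyclopropane → aryl lactone by strain-releasing ring expansion (the oxolane with C5 as carbonyl) → ring A joined at C4, decarboxylation, hydroxylation → lactone reduced and re-closed to the oxolane → ring B phenol freed, ring C joined by aldol → deprotection.
- Stereochemistry: C3 from the amine-catalysed cyclopropanation; C2 trans to C3 by equilibrating closure (steps 5 and 11); C4 by enolate hydroxylation anti to the C3 arm; C8 from an oxazolidinone-directed syn aldol; C7 by Mitsunobu inversion of that adduct to the anti (7S,8R) pair.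

Key step: step 5

Remark: locants are those of the target (oxolane O1, C2 aryl, C3 CH2OH arm, C4 carbinol, C5 methylene; side chain C7 carbinol, C8 ether carbon, C9 CH2OH); ring A is the benzyl guaiacyl on C4, ring B the aryl on C2, ring C the side-chain guaiacyl. The side chain is the anti (erythro) isomer, which a syn-selective boron aldol does not give directly, hence the inversion at C7. Compounds 1, 3, 9, 17, 18 and 21 are taken as purchased.

**Route**

Step 1
Reactants: 1 coniferaldehyde, (E)-3-(4-hydroxy-3-methoxyphenyl)prop-2-enal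
Product: 2 (E)-3-(4-allyloxy-3-methoxyphenyl)prop-2-enal
Conditions: allyl bromide, K2CO3, acetone, 50 °C
Reagents that add atoms: allyl bromide, C=CCBr
Why: Williamson ether synthesis on the only acidic site leaves the enal untouched and gives ring B an oxygen protecting group that zerovalent palladium can later remove beside benzyl and silyl ethers.

Step 2
Reactants: 2 (E)-3-(4-allyloxy-3-methoxyphenyl)prop-2-enal; 3 dimethyl bromomalonate
Product: 4 dimethyl (2S,3R)-2-(4-allyloxy-3-methoxyphenyl)-3-formylcyclopropane-1,1-dicarboxylate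
Conditions: (S)-α,α-diphenylprolinol trimethylsilyl ether (20 mol%), 2,6-lutidine, CH2Cl2, 0 °C
Reagents that add atoms: none
Why: Michael-initiated ring closure under iminium–enamine catalysis, in which the malonate adds to the β-carbon of the E-iminium ion on the face away from the diphenyl(silyloxy)methyl group and the enamine then displaces bromide, so both ring centres are set trans to each other and in the absolute sense needed for C3.

Step 3
Reactants: 4 dimethyl (2S,3R)-2-(4-allyloxy-3-methoxyphenyl)-3-formylcyclopropane-1,1-dicarboxylate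
Product: 5 dimethyl (2S,3R)-2-(4-allyloxy-3-methoxyphenyl)-3-(hydroxymethyl)cyclopropane-1,1-dicarboxylate
Conditions: NaBH4, MeOH, −20 °C; pH 7 buffer; used crude
Reagents that add atoms: none
Why: Chemoselective borohydride reduction of the aldehyde beside the malonate esters, run cold and worked up neutral so that the alcohol should not lactonise onto the cis ester before it is capped.

Step 4
Reactants: 5 dimethyl (2S,3R)-2-(4-allyloxy-3-methoxyphenyl)-3-(hydroxymethyl)cyclopropane-1,1-dicarboxylate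
Product: 6 dimethyl (2S,3R)-2-(4-allyloxy-3-methoxyphenyl)-3-[(tert-butyldiphenylsilyloxy)methyl]cyclopropane-1,1-dicarboxylate
Conditions: t-BuPh2SiCl, imidazole, CH2Cl2, 0 °C to rt
Reagents that add atoms: tert-butyl(chloro)diphenylsilane, CC(C)(C)[Si](Cl)(c1ccccc1)c1ccccc1
Why: Silylation of the primary alcohol with an acid-robust group blocks lactonisation of the arm and keeps this oxygen out of the cation chemistry that follows.

Step 5
Reactants: 6 dimethyl (2S,3R)-2-(4-allyloxy-3-methoxyphenyl)-3-[(tert-butyldiphenylsilyloxy)methyl]cyclopropane-1,1-dicarboxylate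
Product: 8 methyl (3R,4R,5S)-5-(4-allyloxy-3-methoxyphenyl)-4-[(tert-butyldiphenylsilyloxy)methyl]-2-oxooxolane-3-carboxylate, via cyclic ketene acetal 7 (not isolated)
Conditions: Sc(OTf)3 (10 mol%), H2O (3 equiv), ClCH2CH2Cl, 40 °C
Reagents that add atoms: water, O
Why: Sc(OTf)3 chelates the geminal diester and the strained C2–C4 bond ionises to a malonate enolate and a C2 cation stabilised by the para allyloxy group of ring B; an ester carbonyl oxygen closes on C2 to give the 2-methoxy-4,5-dihydrofuran 7, which water hydrolyses at the ketene acetal carbon with loss of methanol to the lactone. The closest known reaction type is the acid-promoted ring-opening lactonisation of 2-arylcyclopropane-1,1-diesters, a donor–acceptor cyclopropane ring expansion. The five-membered ring closes in the 5-exo-trig mode, because the quinoid bond from C2 into ring B lies outside the ring that forms. C3 is never broken and keeps the configuration from step 2; C2 is re-formed trans to the C3 silyloxymethyl arm because closure at this doubly activated benzylic position is reversible and the trans lactone is the more stable; C4, an epimerisable malonate-type CH, should settle trans to the arm as well. The step needs 2,3-trans selectivity and survival of the silyl ether: the first comes from the C3 substituent under equilibrating conditions, the second from the bulk of the tert-butyldiphenylsilyl group and the small amount of water.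

Step 6
Reactants: 9 4-benzyloxy-3-methoxybenzyl alcohol
Product: 10 4-benzyloxy-3-methoxybenzyl bromide
Conditions: PBr3, Et2O, 0 °C; used fresh
Reagents that add atoms: phosphorus tribromide, BrP(Br)Br
Why: Standard conversion of an electron-rich benzylic alcohol into its bromide through the phosphite ester.

Step 7
Reactants: 8 methyl (3R,4R,5S)-5-(4-allyloxy-3-methoxyphenyl)-4-[(tert-butyldiphenylsilyloxy)methyl]-2-oxooxolane-3-carboxylate; 10 4-benzyloxy-3-methoxybenzyl bromide
Product: 11 methyl (3S,4R,5S)-5-(4-allyloxy-3-methoxyphenyl)-3-(4-benzyloxy-3-methoxybenzyl)-4-[(tert-butyldiphenylsilyloxy)methyl]-2-oxooxolane-3-carboxylate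
Conditions: K2CO3, DMF, rt
Reagents that add atoms: none
Why: Malonate-type C-alkylation of the stabilised lactone–ester enolate forms the C4–CH2 bond to ring A, the benzyl group being expected anti to the C3 arm, although this centre is planarised again in steps 8 and 9 and its configuration is of no consequence.

Step 8
Reactants: 11 methyl (3S,4R,5S)-5-(4-allyloxy-3-methoxyphenyl)-3-(4-benzyloxy-3-methoxybenzyl)-4-[(tert-butyldiphenylsilyloxy)methyl]-2-oxooxolane-3-carboxylate
Product: 12 (3S,4R,5S)-5-(4-allyloxy-3-methoxyphenyl)-3-(4-benzyloxy-3-methoxybenzyl)-4-[(tert-butyldiphenylsilyloxy)methyl]oxolan-2-one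
Conditions: LiCl, H2O, DMSO, 130 °C
Reagents that add atoms: none
Why: Krapcho dealkoxycarbonylation, in which chloride demethylates the ester, the carboxylate loses CO2 and the lactone enolate is protonated, mainly to the 3,4-trans epimer (either C4 epimer serves, since step 9 passes through the enolate).

Step 9
Reactants: 12 (3S,4R,5S)-5-(4-allyloxy-3-methoxyphenyl)-3-(4-benzyloxy-3-methoxybenzyl)-4-[(tert-butyldiphenylsilyloxy)methyl]oxolan-2-one
Product: 13 (3S,4R,5S)-5-(4-allyloxy-3-methoxyphenyl)-3-(4-benzyloxy-3-methoxybenzyl)-4-[(tert-butyldiphenylsilyloxy)methyl]-3-hydroxyoxolan-2-one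
Conditions: KN(SiMe3)2, THF, −78 °C; then 3-phenyl-2-(phenylsulfonyl)oxaziridine, −78 °C
Reagents that add atoms: 3-phenyl-2-(phenylsulfonyl)oxaziridine, O=S(=O)(c1ccccc1)N1OC1c1ccccc1
Why: Davis enolate hydroxylation, in which the potassium enolate should be oxidised on the face anti to the adjacent bulky C3 silyloxymethyl group, placing the new tertiary hydroxyl trans and the ring A benzyl group cis to that arm as the target requires.

Step 10
Reactants: 13 (3S,4R,5S)-5-(4-allyloxy-3-methoxyphenyl)-3-(4-benzyloxy-3-methoxybenzyl)-4-[(tert-butyldiphenylsilyloxy)methyl]-3-hydroxyoxolan-2-one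
Product: 14 (2S,3R,4S)-4-(4-allyloxy-3-methoxyphenyl)-2-(4-benzyloxy-3-methoxybenzyl)-3-[(tert-butyldiphenylsilyloxy)methyl]butane-1,2,4-triol
Conditions: LiAlH4, THF, 0 °C
Reagents that add atoms: none
Why: Hydride reduction of the lactone to the primary alcohol and the benzylic alcohol gives the triol without breaking a bond to any stereocentre and leaves allyl, benzyl and silyl ethers alone.

Step 11
Reactants: 14 (2S,3R,4S)-4-(4-allyloxy-3-methoxyphenyl)-2-(4-benzyloxy-3-methoxybenzyl)-3-[(tert-butyldiphenylsilyloxy)methyl]butane-1,2,4-triol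
Product: 15 (3S,4R,5S)-5-(4-allyloxy-3-methoxyphenyl)-3-(4-benzyloxy-3-methoxybenzyl)-4-[(tert-butyldiphenylsilyloxy)methyl]oxolan-3-ol
Conditions: (+)-10-camphorsulfonic acid (10 mol%), CH2Cl2, 0 °C, short reaction time
Reagents that add atoms: none
Why: Acid-catalysed SN1 cycloetherification through the para-allyloxybenzylic cation, captured 5-exo-trig by the primary hydroxyl, re-forms O1–C2 with ring B trans to the C3 arm and anti to the C4 benzyl group (the less crowded and more stable ether), as in the known closure of benzylic hydroxy secolignan diols to 2-aryl oxolane lignans.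

Step 12
Reactants: 15 (3S,4R,5S)-5-(4-allyloxy-3-methoxyphenyl)-3-(4-benzyloxy-3-methoxybenzyl)-4-[(tert-butyldiphenylsilyloxy)methyl]oxolan-3-ol
Product: 16 (3S,4R,5S)-3-(4-benzyloxy-3-methoxybenzyl)-4-[(tert-butyldiphenylsilyloxy)methyl]-5-(4-hydroxy-3-methoxyphenyl)oxolan-3-ol
Conditions: Pd(PPh3)4 (5 mol%), morpholine, THF, rt
Reagents that add atoms: none
Why: Tsuji–Trost deallylation, in which zerovalent palladium ionises the aryl allyl ether to a π-allyl complex that morpholine intercepts, frees only the ring B phenol.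

Step 13
Reactants: 17 (S)-4-benzyl-2-oxazolidinone; 18 bromoacetyl bromide
Product: 19 (S)-4-benzyl-3-(bromoacetyl)oxazolidin-2-one
Conditions: n-BuLi, THF, −78 °C; then 18, −78 to 0 °C
Reagents that add atoms: none
Why: N-Acylation of the lithiated oxazolidinone with the acid bromide is the standard entry to N-haloacetyl imides and does not touch the auxiliary stereocentre.

Step 14
Reactants: 16 (3S,4R,5S)-3-(4-benzyloxy-3-methoxybenzyl)-4-[(tert-butyldiphenylsilyloxy)methyl]-5-(4-hydroxy-3-methoxyphenyl)oxolan-3-ol; 19 (S)-4-benzyl-3-(bromoacetyl)oxazolidin-2-one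
Product: 20 (S)-4-benzyl-3-[(aryloxy)acetyl]oxazolidin-2-one, the aryloxy group being 16 bound through its ring B oxygen
Conditions: K2CO3, acetone, rt
Reagents that add atoms: none
Why: Williamson alkylation of the ring B phenoxide at the activated primary carbon of the α-bromo imide (SN2) forms the aryl ether bond of the side chain and brings in the auxiliary at once, the tertiary alcohol being too weakly acidic to compete.

Step 15
Reactants: 20 (S)-4-benzyl-3-[(aryloxy)acetyl]oxazolidin-2-one; 21 4-benzyloxy-3-methoxybenzaldehyde (O-benzylvanillin)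
Product: 22 (S)-4-benzyl-3-[(2S,3R)-2-(aryloxy)-3-(4-benzyloxy-3-methoxyphenyl)-3-hydroxypropanoyl]oxazolidin-2-one (7,8-syn)
Conditions: Bu2BOTf (2.5 equiv), i-Pr2NEt, CH2Cl2, −78 to 0 °C; then 21, −78 to 0 °C; H2O2, pH 7 buffer, MeOH, 0 °C
Reagents that add atoms: none
Why: Evans boron aldol reaction, in which the Z-dibutylboron enolate adds to the aldehyde through a chair Zimmerman–Traxler transition state on the enolate face away from the auxiliary benzyl group, sets C8 in the configuration of the target and C7 syn to it, the extra boron reagent covering the tertiary hydroxyl until the oxidative work-up.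

Step 16
Reactants: 22 syn aldol imide
Product: 23 (1R,2R)-2-(aryloxy)-1-(4-benzyloxy-3-methoxyphenyl)propane-1,3-diol (7R,8R, syn)
Conditions: NaBH4, THF/H2O, 0 °C to rt
Reagents that add atoms: none
Why: Reductive cleavage of the N-acyl oxazolidinone turns the imide carbonyl into the C9 primary alcohol and releases the auxiliary without epimerising C8.

Step 17
Reactants: 23 (7R,8R)-diol
Product: 24 the 9-O-tert-butyldimethylsilyl ether of 23
Conditions: t-BuMe2SiCl, imidazole, CH2Cl2, 0 °C
Reagents that add atoms: tert-butyl(chloro)dimethylsilane, CC(C)(C)[Si](C)(C)Cl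
Why: Selective silylation of the primary C9 hydroxyl over the hindered benzylic and the tertiary hydroxyl leaves C7–OH as the only alcohol able to react in the next step.

Step 18
Reactants: 24 (7R,8R) C9 silyl ether
Product: 25 the (7S,8R) 7-O-(4-nitrobenzoate) of the C9 silyl ether
Conditions: 4-nitrobenzoic acid, PPh3, DIAD, THF, 0 °C to rt
Reagents that add atoms: 4-nitrobenzoic acid, OC(=O)c1ccc(cc1)[N+](=O)[O-]
Why: Mitsunobu inversion, in which 4-nitrobenzoate displaces the C7 alkoxyphosphonium group by SN2, converts the syn (7R,8R) into the anti (7S,8R) arrangement, while the tertiary alcohol cannot be activated.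

Step 19
Reactants: 25 (7S,8R) 4-nitrobenzoate
Product: 26 the (7S,8R) alcohol carrying both silyl ethers and both benzyl ethers
Conditions: K2CO3, MeOH, rt
Reagents that add atoms: none
Why: Methanolysis (transesterification) of the activated aryl ester takes place at the acyl carbon and so frees the C7 hydroxyl with its new configuration intact.

Step 20
Reactants: 26 (7S,8R) alcohol
Product: 27 (1S,2R)-1-(4-benzyloxy-3-methoxyphenyl)-2-{4-[(2S,3R,4S)-4-(4-benzyloxy-3-methoxybenzyl)-4-hydroxy-3-(hydroxymethyl)oxolan-2-yl]-2-methoxyphenoxy}propane-1,3-diol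
Conditions: Bu4NF, THF, 0 °C to rt
Reagents that add atoms: none
Why: Fluoride-induced desilylation removes the tert-butyldimethylsilyl and the tert-butyldiphenylsilyl ether in one operation and touches neither benzyl ethers nor stereocentres.

Step 21
Reactants: 27 dibenzyl ether of the target
Product: 28 the target, (1S,2R)-1-(4-hydroxy-3-methoxyphenyl)-2-{4-[(2S,3R,4S)-4-hydroxy-4-(4-hydroxy-3-methoxybenzyl)-3-(hydroxymethyl)oxolan-2-yl]-2-methoxyphenoxy}propane-1,3-diol
Conditions: H2 (1 atm), 10% Pd/C, EtOAc/MeOH, rt, stopped at full debenzylation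
Reagents that add atoms: none
Why: Catalytic hydrogenolysis cleaves the two aryl benzyl ethers, which under neutral conditions should go much faster than the benzylic C2–O1 and C7–OH bonds, and releases the ring A and ring C phenols.

**Compound list**

1 | coniferaldehyde, (E)-3-(4-hydroxy-3-methoxyphenyl)prop-2-enal | COc1cc(/C=C/C=O)ccc1O | starting material
2 | (E)-3-(4-allyloxy-3-methoxyphenyl)prop-2-enal | COc1cc(/C=C/C=O)ccc1OCC=C | intermediate
3 | dimethyl bromomalonate | COC(=O)C(Br)C(=O)OC | starting material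
4 | dimethyl (2S,3R)-2-(4-allyloxy-3-methoxyphenyl)-3-formylcyclopropane-1,1-dicarboxylate (aryl and formyl trans) | COC(=O)C1(C(=O)OC)[C@H](c2ccc(OCC=C)c(OC)c2)[C@H]1C=O | intermediate
5 | dimethyl (2S,3R)-2-(4-allyloxy-3-methoxyphenyl)-3-(hydroxymethyl)cyclopropane-1,1-dicarboxylate | COC(=O)C1(C(=O)OC)[C@H](c2ccc(OCC=C)c(OC)c2)[C@H]1CO | intermediate
6 | dimethyl (2S,3R)-2-(4-allyloxy-3-methoxyphenyl)-3-[(tert-butyldiphenylsilyloxy)methyl]cyclopropane-1,1-dicarboxylate | COC(=O)C1(C(=O)OC)[C@H](c2ccc(OCC=C)c(OC)c2)[C@H]1CO[Si](c3ccccc3)(c4ccccc4)C(C)(C)C | intermediate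
7 | methyl (4R,5S)-5-(4-allyloxy-3-methoxyphenyl)-4-[(tert-butyldiphenylsilyloxy)methyl]-2-methoxy-4,5-dihydrofuran-3-carboxylate (cyclic ketene acetal) | COC(=O)C1=C(OC)O[C@H](c2ccc(OCC=C)c(OC)c2)[C@H]1CO[Si](c3ccccc3)(c4ccccc4)C(C)(C)C | intermediate (not isolated)
8 | methyl (3R,4R,5S)-5-(4-allyloxy-3-methoxyphenyl)-4-[(tert-butyldiphenylsilyloxy)methyl]-2-oxooxolane-3-carboxylate (all-trans) | COC(=O)[C@@H]1C(=O)O[C@H](c2ccc(OCC=C)c(OC)c2)[C@H]1CO[Si](c3ccccc3)(c4ccccc4)C(C)(C)C | intermediate
9 | 4-benzyloxy-3-methoxybenzyl alcohol | COc1cc(CO)ccc1OCc2ccccc2 | starting material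
10 | 4-benzyloxy-3-methoxybenzyl bromide | COc1cc(CBr)ccc1OCc2ccccc2 | intermediate
11 | methyl (3S,4R,5S)-5-(4-allyloxy-3-methoxyphenyl)-3-(4-benzyloxy-3-methoxybenzyl)-4-[(tert-butyldiphenylsilyloxy)methyl]-2-oxooxolane-3-carboxylate | COC(=O)[C@@]1(Cc2ccc(OCc3ccccc3)c(OC)c2)C(=O)O[C@H](c4ccc(OCC=C)c(OC)c4)[C@H]1CO[Si](c5ccccc5)(c6ccccc6)C(C)(C)C | intermediate
12 | (3S,4R,5S)-5-(4-allyloxy-3-methoxyphenyl)-3-(4-benzyloxy-3-methoxybenzyl)-4-[(tert-butyldiphenylsilyloxy)methyl]oxolan-2-one | COc1cc(C[C@@H]2C(=O)O[C@H](c3ccc(OCC=C)c(OC)c3)[C@H]2CO[Si](c4ccccc4)(c5ccccc5)C(C)(C)C)ccc1OCc6ccccc6 | intermediate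
13 | (3S,4R,5S)-5-(4-allyloxy-3-methoxyphenyl)-3-(4-benzyloxy-3-methoxybenzyl)-4-[(tert-butyldiphenylsilyloxy)methyl]-3-hydroxyoxolan-2-one | COc1cc(C[C@@]2(O)C(=O)O[C@H](c3ccc(OCC=C)c(OC)c3)[C@H]2CO[Si](c4ccccc4)(c5ccccc5)C(C)(C)C)ccc1OCc6ccccc6 | intermediate
14 | (2S,3R,4S)-4-(4-allyloxy-3-methoxyphenyl)-2-(4-benzyloxy-3-methoxybenzyl)-3-[(tert-butyldiphenylsilyloxy)methyl]butane-1,2,4-triol | COc1cc(C[C@@](O)(CO)[C@H](CO[Si](c2ccccc2)(c3ccccc3)C(C)(C)C)[C@H](O)c4ccc(OCC=C)c(OC)c4)ccc1OCc5ccccc5 | intermediate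
15 | (3S,4R,5S)-5-(4-allyloxy-3-methoxyphenyl)-3-(4-benzyloxy-3-methoxybenzyl)-4-[(tert-butyldiphenylsilyloxy)methyl]oxolan-3-ol | COc1cc(C[C@@]2(O)CO[C@H](c3ccc(OCC=C)c(OC)c3)[C@H]2CO[Si](c4ccccc4)(c5ccccc5)C(C)(C)C)ccc1OCc6ccccc6 | intermediate
16 | (3S,4R,5S)-3-(4-benzyloxy-3-methoxybenzyl)-4-[(tert-butyldiphenylsilyloxy)methyl]-5-(4-hydroxy-3-methoxyphenyl)oxolan-3-ol | COc1cc(C[C@@]2(O)CO[C@H](c3ccc(O)c(OC)c3)[C@H]2CO[Si](c4ccccc4)(c5ccccc5)C(C)(C)C)ccc1OCc6ccccc6 | intermediate
17 | (S)-4-benzyl-2-oxazolidinone | O=C1N[C@@H](Cc2ccccc2)CO1 | starting material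
18 | bromoacetyl bromide | BrCC(Br)=O | starting material
19 | (S)-4-benzyl-3-(bromoacetyl)oxazolidin-2-one | O=C1N(C(=O)CBr)[C@@H](Cc2ccccc2)CO1 | intermediate
20 | (S)-4-benzyl-3-[(aryloxy)acetyl]oxazolidin-2-one, aryloxy = 16 bound through its ring B oxygen | COc1cc(C[C@@]2(O)CO[C@H](c3ccc(OCC(=O)N4C(=O)OC[C@@H]4Cc5ccccc5)c(OC)c3)[C@H]2CO[Si](c6ccccc6)(c7ccccc7)C(C)(C)C)ccc1OCc8ccccc8 | intermediate
21 | 4-benzyloxy-3-methoxybenzaldehyde (O-benzylvanillin) | COc1cc(C=O)ccc1OCc2ccccc2 | starting material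
22 | (S)-4-benzyl-3-[(2S,3R)-2-(aryloxy)-3-(4-benzyloxy-3-methoxyphenyl)-3-hydroxypropanoyl]oxazolidin-2-one (syn aldol) | COc1cc(C[C@@]2(O)CO[C@H](c3ccc(O[C@H](C(=O)N4C(=O)OC[C@@H]4Cc5ccccc5)[C@H](O)c6ccc(OCc7ccccc7)c(OC)c6)c(OC)c3)[C@H]2CO[Si](c8ccccc8)(c9ccccc9)C(C)(C)C)ccc1OCc%10ccccc%10 | intermediate
23 | (1R,2R)-2-(aryloxy)-1-(4-benzyloxy-3-methoxyphenyl)propane-1,3-diol (7R,8R, syn) | COc1cc(C[C@@]2(O)CO[C@H](c3ccc(O[C@H](CO)[C@H](O)c4ccc(OCc5ccccc5)c(OC)c4)c(OC)c3)[C@H]2CO[Si](c6ccccc6)(c7ccccc7)C(C)(C)C)ccc1OCc8ccccc8 | intermediate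
24 | 9-O-tert-butyldimethylsilyl ether of 23 (7R,8R) | COc1cc(C[C@@]2(O)CO[C@H](c3ccc(O[C@H](CO[Si](C)(C)C(C)(C)C)[C@H](O)c4ccc(OCc5ccccc5)c(OC)c4)c(OC)c3)[C@H]2CO[Si](c6ccccc6)(c7ccccc7)C(C)(C)C)ccc1OCc8ccccc8 | intermediate
25 | (7S,8R) 7-O-(4-nitrobenzoate) of the C9 silyl ether | COc1cc(C[C@@]2(O)CO[C@H](c3ccc(O[C@H](CO[Si](C)(C)C(C)(C)C)[C@@H](OC(=O)c4ccc(cc4)[N+](=O)[O-])c5ccc(OCc6ccccc6)c(OC)c5)c(OC)c3)[C@H]2CO[Si](c7ccccc7)(c8ccccc8)C(C)(C)C)ccc1OCc9ccccc9 | intermediate
26 | (7S,8R) alcohol, anti, with both silyl and both benzyl ethers | COc1cc(C[C@@]2(O)CO[C@H](c3ccc(O[C@H](CO[Si](C)(C)C(C)(C)C)[C@@H](O)c4ccc(OCc5ccccc5)c(OC)c4)c(OC)c3)[C@H]2CO[Si](c6ccccc6)(c7ccccc7)C(C)(C)C)ccc1OCc8ccccc8 | intermediate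
27 | (1S,2R)-1-(4-benzyloxy-3-methoxyphenyl)-2-{4-[(2S,3R,4S)-4-(4-benzyloxy-3-methoxybenzyl)-4-hydroxy-3-(hydroxymethyl)oxolan-2-yl]-2-methoxyphenoxy}propane-1,3-diol | COc1cc(C[C@@]2(O)CO[C@H](c3ccc(O[C@H](CO)[C@@H](O)c4ccc(OCc5ccccc5)c(OC)c4)c(OC)c3)[C@H]2CO)ccc1OCc6ccccc6 | intermediate
28 | (1S,2R)-1-(4-hydroxy-3-methoxyphenyl)-2-{4-[(2S,3R,4S)-4-hydroxy-4-(4-hydroxy-3-methoxybenzyl)-3-(hydroxymethyl)oxolan-2-yl]-2-methoxyphenoxy}propane-1,3-diol | COc1cc(C[C@@]2(O)CO[C@H](c3ccc(O[C@H](CO)[C@@H](O)c4ccc(O)c(OC)c4)c(OC)c3)[C@H]2CO)ccc1O | target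

**Step count and risks**

Total step count: 21. Longest linear sequence: 19 (steps 1–5, 7–12, 14–21).

Steps most likely to fail:

Step 5. The Lewis acid may strip the silyl ether, after which the freed arm would lactonise onto an ester. The benzylic cation may also be captured by another electron-rich arene, or lose the C3 proton to give an open-chain alkene. The fallback sets out from 6 and removes the Lewis acid altogether. Both esters are saponified with KOH in aqueous methanol to (2S,3R)-2-(4-allyloxy-3-methoxyphenyl)-3-[(tert-butyldiphenylsilyloxy)methyl]cyclopropane-1,1-dicarboxylic acid F1. On gentle warming in toluene the diacid should open its own ring, one carboxyl group capturing the C2 cation, to give (3R,4R,5S)-5-(4-allyloxy-3-methoxyphenyl)-4-[(tert-butyldiphenylsilyloxy)methyl]-2-oxooxolane-3-carboxylic acid F2. Esterification with trimethylsilyldiazomethane in methanol comes back to the route at 8.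

Step 11. The C2 cation may be trapped by ring A in a Friedel–Crafts closure to an aryltetralin (the cyclolignan pathway), the tertiary alcohol may dehydrate, or the 2,3-cis ether may form. The fallback sets out from 13 and never breaks O1–C2. The lactone is reduced with i-Bu2AlH in CH2Cl2 at −78 °C to the lactol (3S,4R,5S)-5-(4-allyloxy-3-methoxyphenyl)-3-(4-benzyloxy-3-methoxybenzyl)-4-[(tert-butyldiphenylsilyloxy)methyl]oxolane-2,3-diol F3, a mixture of anomers. Ionic reduction with Et3SiH and BF3·OEt2 at −78 °C removes the anomeric oxygen through the C5 oxocarbenium ion and comes back to the route at 15, bypassing 14.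

Step 18. The electron-rich benzylic oxyphosphonium ion may ionise, which would cost stereospecificity. It may instead eliminate to the enol ether, or fail to react for steric reasons. The fallback sets out from 24 and replaces substitution by oxidation and reduction. Dess–Martin periodinane in CH2Cl2 gives the α-aryloxy ketone F4 (C7 carbonyl, C8 unchanged). Zn(BH4)2 in Et2O at −20 °C should reduce it under chelation control, zinc bridging the ketone and the C8 ether oxygen and hydride arriving opposite the C9 arm, to the anti alcohol. The fallback comes back to the route at 26, bypassing 25.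

**Further compounds**

F1 | step 5 | (2S,3R)-2-(4-allyloxy-3-methoxyphenyl)-3-[(tert-butyldiphenylsilyloxy)methyl]cyclopropane-1,1-dicarboxylic acid | OC(=O)C1(C(O)=O)[C@H](c2ccc(OCC=C)c(OC)c2)[C@H]1CO[Si](c3ccccc3)(c4ccccc4)C(C)(C)C
F2 | step 5 | (3R,4R,5S)-5-(4-allyloxy-3-methoxyphenyl)-4-[(tert-butyldiphenylsilyloxy)methyl]-2-oxooxolane-3-carboxylic acid | OC(=O)[C@@H]1C(=O)O[C@H](c2ccc(OCC=C)c(OC)c2)[C@H]1CO[Si](c3ccccc3)(c4ccccc4)C(C)(C)C
F3 | step 11 | (3S,4R,5S)-5-(4-allyloxy-3-methoxyphenyl)-3-(4-benzyloxy-3-methoxybenzyl)-4-[(tert-butyldiphenylsilyloxy)methyl]oxolane-2,3-diol (lactol, both anomers) | COc1cc(C[C@@]2(O)C(O)O[C@H](c3ccc(OCC=C)c(OC)c3)[C@H]2CO[Si](c4ccccc4)(c5ccccc5)C(C)(C)C)ccc1OCc6ccccc6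
F4 | step 18 | (8R)-7-ketone of 24, 2-(aryloxy)-1-(4-benzyloxy-3-methoxyphenyl)-3-(tert-butyldimethylsilyloxy)propan-1-one | COc1cc(C[C@@]2(O)CO[C@H](c3ccc(O[C@H](CO[Si](C)(C)C(C)(C)C)C(=O)c4ccc(OCc5ccccc5)c(OC)c4)c(OC)c3)[C@H]2CO[Si](c6ccccc6)(c7ccccc7)C(C)(C)C)ccc1OCc8ccccc8
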